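**Strategy.** The route rests on cutting the furan ring of the benzofuran at O1–C2 and C3–C3a, which splits the target into two flavonoid-type halves: benzyl-protected phloretin and a diaryl ynone. The key step relies on O1 and C3a being, respectively, the hydrogen-bonded 2'-hydroxyl oxygen of phloretin and the one unsubstituted carbon next to it (C3') on the phloroglucinol ring, with the dihydrochalcone acyl chain already in place at C7. In one pot, conjugate addition of the phenol and palladium-catalysed dehydrogenative C–H/C–H coupling close the furan ring and complete the carbon skeleton. The precursors are 4,4',6'-tri-O-benzylphloretin, which has a single free phenol, and a tris-benzylated 1,3-diarylprop-2-yn-1-one.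

Key step: step 5

Remark on the chemistry: 1-[2,4-bis(benzyloxy)-6-hydroxyphenyl]ethanone, 4-(benzyloxy)benzaldehyde, 2,4-bis(benzyloxy)benzaldehyde and 1-(benzyloxy)-4-ethynylbenzene are assumed to be purchased. Tribenzylphloretin is assembled from two of these benzylated building blocks, so the position of its single free hydroxyl (ortho to the ketone, which places the acyl chain at C7) is fixed by the acetophenone. The target has no stereocentre; the propargylic alcohol is racemic and its carbinol centre is removed on oxidation.

**Step 1**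
Reactants: 1 1-[2,4-bis(benzyloxy)-6-hydroxyphenyl]ethanone; 2 4-(benzyloxy)benzaldehyde
Product: 3 (E)-1-[2,4-bis(benzyloxy)-6-hydroxyphenyl]-3-[4-(benzyloxy)phenyl]prop-2-en-1-one (2'-hydroxy-4,4',6'-tris(benzyloxy)chalcone)
Conditions: KOH (50% aq., 10 equiv), EtOH, rt; then aq. HCl to pH 5, 0 °C
Reagents that add atoms: none
Why: Claisen–Schmidt condensation of the methyl ketone enolate with the non-enolisable aldehyde, followed by E1cB dehydration, should give the thermodynamically preferred E-enone; in strong base the product is held as its phenoxide, which suppresses ring closure to the flavanone.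

**Step 2**
Reactants: 3 (E)-1-[2,4-bis(benzyloxy)-6-hydroxyphenyl]-3-[4-(benzyloxy)phenyl]prop-2-en-1-one
Product: 4 4,4',6'-tri-O-benzylphloretin, i.e. 1-[2,4-bis(benzyloxy)-6-hydroxyphenyl]-3-[4-(benzyloxy)phenyl]propan-1-one
Conditions: H2 (4 bar), RhCl(PPh3)3 (5 mol %), toluene/EtOH (1:1), 50 °C
Reagents that add atoms: none
Why: Homogeneous hydrogenation with RhCl(PPh3)3 should saturate the disubstituted enone C=C chemoselectively, since this catalyst neither hydrogenolyses aryl benzyl ethers nor reduces aryl ketones.

**Step 3**
Reactants: 5 1-(benzyloxy)-4-ethynylbenzene; 6 2,4-bis(benzyloxy)benzaldehyde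
Product: 8 1-[2,4-bis(benzyloxy)phenyl]-3-[4-(benzyloxy)phenyl]prop-2-yn-1-ol (racemic), via lithium [4-(benzyloxy)phenyl]acetylide 7 (not isolated)
Conditions: n-BuLi (1.05 equiv), THF, −78 °C; then 6, −78 to 0 °C; aq. NH4Cl
Reagents that add atoms: none
Why: Deprotonation of the terminal alkyne and 1,2-addition of the lithium acetylide to the non-enolisable aromatic aldehyde is a standard carbonyl alkynylation; the carbinol centre forms without control as a racemate and is removed in step 4.

**Step 4**
Reactants: 8 1-[2,4-bis(benzyloxy)phenyl]-3-[4-(benzyloxy)phenyl]prop-2-yn-1-ol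
Product: 9 1-[2,4-bis(benzyloxy)phenyl]-3-[4-(benzyloxy)phenyl]prop-2-yn-1-one
Conditions: MnO2 (10 equiv), CH2Cl2, rt
Reagents that add atoms: none
Why: MnO2 oxidation of a secondary alcohol that is both benzylic and propargylic should give the conjugated ynone under neutral conditions that leave the benzyl ethers and the alkyne untouched.

**Step 5**
Reactants: 4 4,4',6'-tri-O-benzylphloretin; 9 1-[2,4-bis(benzyloxy)phenyl]-3-[4-(benzyloxy)phenyl]prop-2-yn-1-one
Product: 11 1-{4,6-bis(benzyloxy)-3-[2,4-bis(benzyloxy)benzoyl]-2-[4-(benzyloxy)phenyl]-1-benzofuran-7-yl}-3-[4-(benzyloxy)phenyl]propan-1-one (hexa-O-benzyl ether of the target), via β-aryloxy enone 10 (not isolated)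
Conditions: K2CO3 (0.2 equiv), dry DMF, 60 °C; then Pd(OAc)2 (10 mol %), Cu(OAc)2 (2.2 equiv), PivOH (0.3 equiv), 110 °C, N2, one pot
Reagents that add atoms: none
Why: Catalytic carbonate ionises the single phenol of 4 and the phenoxide adds to the alkyne carbon of 9 remote from the carbonyl (the one bearing the 4-benzyloxyphenyl group), so that protonation gives β-aryloxy enone 10 and sets the O1–C2 bond. Divalent palladium then metalates the electron-rich α-carbon of this vinylogous ester, pivalate-assisted concerted metalation–deprotonation brings in the neighbouring aryl C3'–H, and reductive elimination forges C3–C3a while Cu(OAc)2 reoxidises zerovalent palladium to the divalent state. The closest known reaction type is the palladium-catalysed oxidative cyclisation of 3-aryloxyacrylates and related phenol–alkyne adducts to 3-acylbenzofurans, itself a variant of the oxidative annulation of phenols with internal alkynes. The furan ring closes by C–C reductive elimination from a six-membered oxapalladacycle (Pd, C3, C2, O1, C7a, C3a), i.e. an intramolecular vinyl–aryl dehydrogenative coupling, and the E/Z geometry of 10 should be irrelevant because the isomers interconvert by reversible conjugate addition and through the α-palladated oxocarbenium form. No stereocentre is created. Regiocontrol is required and is built into the substrates: a heteroatom nucleophile can only attack the β-carbon of the ynone (hence 2-aryl, 3-aroyl), 4 offers one hydroxyl, and that hydroxyl has a single unsubstituted ortho carbon because the other carries the acyl chain, while the weak base ionises only the phenol so that O-addition rather than C-addition through the ketone enolate is expected.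

**Step 6**
Reactants: 11 hexa-O-benzyl ether of the target
Product: 12 1-[3-(2,4-dihydroxybenzoyl)-4,6-dihydroxy-2-(4-hydroxyphenyl)-1-benzofuran-7-yl]-3-(4-hydroxyphenyl)propan-1-one (CNP0181782.0)
Conditions: H2 (1 atm), 10% Pd/C, THF/MeOH (1:1), rt
Reagents that add atoms: none
Why: Catalytic hydrogenolysis should cleave all six aryl benzyl ethers as toluene, while the aromatic furan and the two aryl ketones, which become hydrogen-bonded to ortho hydroxyls as the phenols are freed, should resist reduction at ambient pressure.

**Compound list**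
1 | 1-[2,4-bis(benzyloxy)-6-hydroxyphenyl]ethanone | CC(=O)c1c(O)cc(OCc2ccccc2)cc1OCc1ccccc1 | starting material
2 | 4-(benzyloxy)benzaldehyde | O=Cc1ccc(OCc2ccccc2)cc1 | starting material
3 | (E)-1-[2,4-bis(benzyloxy)-6-hydroxyphenyl]-3-[4-(benzyloxy)phenyl]prop-2-en-1-one | O=C(/C=C/c1ccc(OCc2ccccc2)cc1)c1c(O)cc(OCc2ccccc2)cc1OCc1ccccc1 | intermediate
4 | 4,4',6'-tri-O-benzylphloretin, 1-[2,4-bis(benzyloxy)-6-hydroxyphenyl]-3-[4-(benzyloxy)phenyl]propan-1-one | O=C(CCc1ccc(OCc2ccccc2)cc1)c1c(O)cc(OCc2ccccc2)cc1OCc1ccccc1 | intermediate
5 | 1-(benzyloxy)-4-ethynylbenzene | C#Cc1ccc(OCc2ccccc2)cc1 | starting material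
6 | 2,4-bis(benzyloxy)benzaldehyde | O=Cc1ccc(OCc2ccccc2)cc1OCc1ccccc1 | starting material
7 | lithium [4-(benzyloxy)phenyl]acetylide | [Li]C#Cc1ccc(OCc2ccccc2)cc1 | intermediate
8 | 1-[2,4-bis(benzyloxy)phenyl]-3-[4-(benzyloxy)phenyl]prop-2-yn-1-ol (racemic) | OC(C#Cc1ccc(OCc2ccccc2)cc1)c1ccc(OCc2ccccc2)cc1OCc1ccccc1 | intermediate
9 | 1-[2,4-bis(benzyloxy)phenyl]-3-[4-(benzyloxy)phenyl]prop-2-yn-1-one | O=C(C#Cc1ccc(OCc2ccccc2)cc1)c1ccc(OCc2ccccc2)cc1OCc1ccccc1 | intermediate
10 | 3-{3,5-bis(benzyloxy)-2-[3-(4-(benzyloxy)phenyl)propanoyl]phenoxy}-1-[2,4-bis(benzyloxy)phenyl]-3-[4-(benzyloxy)phenyl]prop-2-en-1-one (mixture of alkene isomers, geometry not specified) | O=C(CCc1ccc(OCc2ccccc2)cc1)c1c(OC(=CC(=O)c2ccc(OCc3ccccc3)cc2OCc2ccccc2)c2ccc(OCc3ccccc3)cc2)cc(OCc2ccccc2)cc1OCc1ccccc1 | intermediate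
11 | 1-{4,6-bis(benzyloxy)-3-[2,4-bis(benzyloxy)benzoyl]-2-[4-(benzyloxy)phenyl]-1-benzofuran-7-yl}-3-[4-(benzyloxy)phenyl]propan-1-one | O=C(CCc1ccc(OCc2ccccc2)cc1)c1c(OCc2ccccc2)cc(OCc2ccccc2)c2c(C(=O)c3ccc(OCc4ccccc4)cc3OCc3ccccc3)c(-c3ccc(OCc4ccccc4)cc3)oc12 | intermediate
12 | 1-[3-(2,4-dihydroxybenzoyl)-4,6-dihydroxy-2-(4-hydroxyphenyl)-1-benzofuran-7-yl]-3-(4-hydroxyphenyl)propan-1-one | O=C(CCc1ccc(O)cc1)c1c(O)cc(O)c2c(C(=O)c3ccc(O)cc3O)c(-c3ccc(O)cc3)oc12 | target

**Step count.** Total: 6 steps. Longest linear sequence: 4 steps (steps 1, 2, 5, 6 or steps 3, 4, 5, 6).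

**Steps most likely to fail**

Step 5 (highest risk). Three processes may interfere:
- The hydrogen-bonded, ortho-acylated phenoxide may add slowly, or the adduct may revert at the temperature of the oxidative stage.
- Palladation may stall at the enol ether or be diverted into intermolecular coupling.
- The CH2–CH2 chain may be dehydrogenated to a chalcone; this alone would be repaired by the hydrogenation in step 6.

Fallback, setting out from 4 and returning at 11: the C–H/C–H coupling is replaced by a halide-based closure. Iodination of 4 at the less hindered activated position next to the free hydroxyl (NIS, MeCN, 0 °C) should give 1-[4,6-bis(benzyloxy)-2-hydroxy-3-iodophenyl]-3-[4-(benzyloxy)phenyl]propan-1-one F1. Base-mediated oxa-Michael addition of F1 to ynone 9 (K2CO3, DMF) should give 3-{3,5-bis(benzyloxy)-2-iodo-6-[3-(4-(benzyloxy)phenyl)propanoyl]phenoxy}-1-[2,4-bis(benzyloxy)phenyl]-3-[4-(benzyloxy)phenyl]prop-2-en-1-one F2. An intramolecular Heck-type cyclisation (Pd(OAc)2, PPh3, K2CO3, DMF, 90 °C), as known for 3-(2-iodoaryloxy)acrylates, should then deliver 11.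

Step 2. Turnover on the conjugated, chelated enone may be slow. Forcing the reaction or switching to a heterogeneous catalyst may start to cleave benzyl ethers, and prolonged heating may let the 2'-hydroxychalcone close to the flavanone. Fallback, setting out from 3 and returning at 4: chemoselectivity is given up and the protecting pattern is rebuilt. Exhaustive hydrogenation of 3 (H2, 10% Pd/C, EtOAc/MeOH, rt) should saturate the alkene and cleave all three benzyl ethers to give phloretin F3, which is also an article of commerce. Williamson benzylation of F3 (BnBr 3.1 equiv, K2CO3, acetone, reflux) should then etherify the 4-, 4'- and one of the two equivalent ortho hydroxyls. The remaining hydroxyl is held in a six-membered hydrogen bond to the ketone and should be too poorly nucleophilic to consume the limited bromide, so the product should be 4.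

Step 6. Cleavage of six ethers may be incomplete because partly deprotected material is poorly soluble or residual copper from step 5 poisons the catalyst, and forcing the reaction may reduce the diaryl ketone. Fallback, setting out from 11 and returning at 12: Lewis-acid debenzylation with BCl3 and pentamethylbenzene as benzyl-cation scavenger (CH2Cl2, −78 °C) should give 12 directly without a reducing agent; no additional compound arises on this path (none F0).

**Further compounds**
F1 | step 5 | 1-[4,6-bis(benzyloxy)-2-hydroxy-3-iodophenyl]-3-[4-(benzyloxy)phenyl]propan-1-one | O=C(CCc1ccc(OCc2ccccc2)cc1)c1c(O)c(I)c(OCc2ccccc2)cc1OCc1ccccc1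
F2 | step 5 | 3-{3,5-bis(benzyloxy)-2-iodo-6-[3-(4-(benzyloxy)phenyl)propanoyl]phenoxy}-1-[2,4-bis(benzyloxy)phenyl]-3-[4-(benzyloxy)phenyl]prop-2-en-1-one (alkene geometry not specified) | O=C(CCc1ccc(OCc2ccccc2)cc1)c1c(OC(=CC(=O)c2ccc(OCc3ccccc3)cc2OCc2ccccc2)c2ccc(OCc3ccccc3)cc2)c(I)c(OCc2ccccc2)cc1OCc1ccccc1
F3 | step 2 | phloretin, 3-(4-hydroxyphenyl)-1-(2,4,6-trihydroxyphenyl)propan-1-one | O=C(CCc1ccc(O)cc1)c1c(O)cc(O)cc1O
F0 | step 6 | none | none
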